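The ratio of target to other capture product is the number to watch in the violet flask. It stands near 4.08 in the violet run. It stands near 7.02 in the grey run, which has 150 mM of first nucleophile instead of 100 mM.

| setting | violet | grey | flask |
|---|---|---|---|
| substrate | 20 mM | 20 mM | 20 mM |
| first nucleophile | 100 mM | 150 mM | 100 mM |
| gas | 9.7 mM (held) | 9.7 mM (held) | 9.7 mM (held) |
| remark | the very flask that is asked about, followed so far | run made earlier |  |
| time |  |  | 15 d |

| run | time / d | target / % | other capture product / % |
|---|---|---|---|
| violet | 0.500 | 32.7 | 7.9 |
| violet | 1.67 | 32.6 | 9.5 |
| violet | 3.00 | 32.6 | 5.7 |
| violet | 4.00 | 31.6 | 8.5 |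
| violet | 6.00 | 33.6 | 8.4 |
| grey | 1.04 | 43.8 | 7.8 |
| grey | 2.50 | 43.0 | 3.5 |
| grey | 5.00 | 42.1 | 6.2 |
| grey | 8.00 | 42.4 | 6.6 |
| grey | 10.0 | 43.5 | 6.5 |

(standard deviation of a reading: 1 percentage point)

1. share of target in target plus other capture product at 15 min
2. share of target in target plus other capture product at 10 h
3. share of target in target plus other capture product at 15 d

- at the start none of the gas is in solution

Both runs are flat from their first reading. In the violet run the two products together hold 40.6 % of the substrate, so a third sink takes the rest. We read two rates here: capture by the first nucleophile, and capture by something that comes from the gas. A third sink taking from one common supply drops out of their ratio. The violet target amounts to 6.52 mM against 100 mM charged, so the first capture is pseudo-first-order.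

Target over other capture product, divided by charged first nucleophile over gas saturation, gives 0.396 in the violet run and 0.454 in the grey run. These are scattered readings, so we take their mean, 0.425, as the capture ratio.

For the violet flask this gives a product ratio of 4.38, a share of 81.4 % at 15 d, and the same at 10 h. The time 15 min lies before the first violet reading, so we have no reading of how far the gas, which starts with none in solution, has entered by then. We expect a higher share there and give no number.

The forecast says 88 %, 81 % and 80.3 %, its last figure a little below ours, and holds that early on “the other product lags and the target share should be higher”.

The violet flask gives 86.3 % at 15 min, 82.4 % at 10 h and 82.4 % at 15 d.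

    substrate → intermediate (k = 9.00 × 10⁻⁴ /s)
    first nucleophile + intermediate → target (k = 0.00570 /M/s)
    intermediate → solvolysis product (k = 9.70 × 10⁻⁴ /s)
    gas ⇌ second nucleophile, rate k4*(csat - [second nucleophile]) (kL = 0.00230 /s)
    second nucleophile + intermediate → other capture product (k = 0.0140 /M/s)

At 0.00893 d in the violet flask, the intermediate has a half-life of 0.34 h against first nucleophile and 0.072 d against second nucleophile, a factor of 5.08. At 15.0 d that flask holds 33.6 % target and 7.19 % other capture product. For a neighbour flask with 250 mM of first nucleophile, the capture ratio gives a product ratio of 10.9 and a share of 91.6 %; that neighbour ends at 92.4 %.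

The runs were generated by integration with constants of no real substance.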